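**Retrosynthetic overview**
- The target is numbered as a 1-tetralone (C1 ketone, C4 stereocentre, C4a/C8a ring fusion). The last step only removes three MOM ethers from the protected tetralone.
- Key disconnection: C1–C8a and C3–C4 are cut together. The precursor is an ortho-bromo diarylmethyl methyl ether plus cyclopropanone (from its ethyl hemiacetal); Grignard addition and strain-release, nickel-catalysed ring-opening alkylation run in one flask. The cyclohexanone ring is the only ring built, and it is built last.
- Enabling feature: C8a (bromine-bearing, between C8–O and C4a) and C4 (a 1-naphthylmethyl C–OMe carbon on C4a) form an ortho nucleophile/electrophile pair. Cyclopropanone bridges it: C1 is electrophilic, C3 becomes nucleophilic on ring opening. The naphthalene ring on C4 lets nickel insert into C4–O.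
- The (R)-ether comes from catalytic asymmetric transfer of the naphthyl group to the bromo aldehyde, then O-methylation. Inversion at C4 in the key step gives (S).
- The naphthyl bromide comes from 5-methoxynaphthalen-1-ol (para-bromination, MOM); the aldehyde from 2-bromo-3-hydroxy-4-methoxybenzaldehyde (demethylation, MOM).

Key step: step 7

Remark: tetralone numbering is used for the target and its precursors throughout, and 5-methoxynaphthalen-1-ol, 2-bromo-3-hydroxy-4-methoxybenzaldehyde and 1-ethoxycyclopropan-1-ol (cyclopropanone ethyl hemiacetal) are taken as commercial.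

Step 1
Reactants: 1 5-methoxynaphthalen-1-ol
Product: 2 4-bromo-5-methoxynaphthalen-1-ol
Conditions: N-bromosuccinimide (1.0 equiv), MeCN, −20 °C
Reagents that add atoms: N-bromosuccinimide, O=C1CCC(=O)N1Br
Why: Electrophilic aromatic bromination, in which the free hydroxyl is the strongest activator and should direct bromine para to itself, to C4, the alpha position that 1,5-dioxygenated naphthalenes favour.

Step 2
Reactants: 2 4-bromo-5-methoxynaphthalen-1-ol
Product: 3 1-bromo-8-methoxy-4-(methoxymethoxy)naphthalene
Conditions: NaH, chloromethyl methyl ether, DMF, 0 °C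
Reagents that add atoms: chloromethyl methyl ether, COCCl
Why: Williamson-type O-alkylation of the sodium naphthoxide should give the MOM ether, which tolerates organolithium, organozinc, Grignard and nickel chemistry and is removed by acid.

Step 3
Reactants: 4 2-bromo-3-hydroxy-4-methoxybenzaldehyde
Product: 5 2-bromo-3,4-dihydroxybenzaldehyde
Conditions: BBr3, CH2Cl2, −78 → 0 °C; then H2O
Reagents that add atoms: none
Why: Lewis acid cleavage of the aryl methyl ether by BBr3 should free the catechol while the aldehyde and the aryl bromide stay untouched.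

Step 4
Reactants: 5 2-bromo-3,4-dihydroxybenzaldehyde
Product: 6 2-bromo-3,4-bis(methoxymethoxy)benzaldehyde
Conditions: NaH (2.2 equiv), chloromethyl methyl ether (2.2 equiv), DMF, 0 °C
Reagents that add atoms: chloromethyl methyl ether, COCCl
Why: Double Williamson-type O-alkylation should protect both phenols as MOM ethers, so that all three phenol protecting groups of the route fall in one final acid step.

Step 5
Reactants: 3 1-bromo-8-methoxy-4-(methoxymethoxy)naphthalene; 6 2-bromo-3,4-bis(methoxymethoxy)benzaldehyde
Product: 10 (R)-[2-bromo-3,4-bis(methoxymethoxy)phenyl][8-methoxy-4-(methoxymethoxy)naphthalen-1-yl]methanol, via naphthyllithium 7 (not isolated), via naphthylzinc chloride 8 (not isolated), via butyl(naphthyl)zinc 9 (not isolated)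
Conditions: n-BuLi, t-BuOMe, −78 °C; ZnCl2, 0 °C; n-BuLi, −78 → 0 °C; TEEDA, toluene; (+)-MIB (5 mol%), then 6, 0 °C; H2O
Reagents that add atoms: none
Why: Catalytic asymmetric aryl transfer (bromine–lithium exchange, transmetalation to the mixed aryl(butyl)zinc, amino alcohol-catalysed 1,2-addition), in which the zinc chelate of (+)-MIB, (2R)-3-exo-morpholinoisoborneol, should deliver the naphthyl group to the Re face of the aldehyde and set the (R) carbinol centre while TEEDA masks LiCl and suppresses the unselective background addition.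

Step 6
Reactants: 10 (R)-[2-bromo-3,4-bis(methoxymethoxy)phenyl][8-methoxy-4-(methoxymethoxy)naphthalen-1-yl]methanol
Product: 11 1-[(R)-[2-bromo-3,4-bis(methoxymethoxy)phenyl](methoxy)methyl]-8-methoxy-4-(methoxymethoxy)naphthalene
Conditions: NaH, MeI, THF, 0 → 25 °C
Reagents that add atoms: iodomethane, CI
Why: Williamson etherification of the sodium alkoxide with iodomethane does not touch the C–O stereocentre, so the (R) configuration should be kept.

Step 7
Reactants: 11 1-[(R)-[2-bromo-3,4-bis(methoxymethoxy)phenyl](methoxy)methyl]-8-methoxy-4-(methoxymethoxy)naphthalene; 12 1-ethoxycyclopropan-1-ol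
Product: 17 (S)-4-[8-methoxy-4-(methoxymethoxy)naphthalen-1-yl]-7,8-bis(methoxymethoxy)-3,4-dihydronaphthalen-1(2H)-one, via hemiacetal magnesium salt 13 (not isolated), via cyclopropanone 14 (not isolated), via arylmagnesium bromide 15 (not isolated), via magnesium cyclopropanolate 16 (not isolated)
Conditions: Mg turnings, LiCl, THF, 25 °C; cannulate onto 12 + MeMgBr (THF, −20 °C), −20 → 25 °C; Ni(cod)2 (10 mol%), DPEphos (20 mol%), toluene, 25 → 50 °C; H2O
Reagents that add atoms: none
Why: Proposed new method: magnesium inserts into the C8a–Br bond to give Grignard 15, which adds to cyclopropanone 14 (set free from hemiacetal salt 13) and so forms C1–C8a; zerovalent nickel then inserts with inversion into the 1-naphthylmethyl C4–OMe bond (the neighbouring magnesium alkoxide acts as internal Lewis acid), the cyclopropanolate moves to divalent nickel, strain-driven β-carbon elimination opens the three-membered ring to a seven-membered benzyl/alkyl nickelacycle, and C(sp3)–C(sp3) reductive elimination forms C3–C4 and returns zerovalent nickel. Closest known reaction types are the addition of Grignard reagents to cyclopropanone hemiacetal magnesium salts, the stereospecific nickel-catalysed Kumada coupling of enantioenriched diarylmethyl (naphthylmethyl) methyl ethers with alkyl Grignard reagents, and the ring-opening cross-coupling of cyclopropanols through metal homoenolates; what is new is their merger into an intramolecular ring-opening alkylation of a benzylic ether. The cyclohexanone ring closes by reductive elimination from the seven-membered nickelacycle (Ni, C4, C4a, C8a, C1, C2, C3), formally a 6-exo-tet displacement of methoxide at C4 by the homoenolate carbon C3. The C4 stereocentre is controlled by the configuration of the C4–OMe carbon of 11: inversion in the oxidative addition and retention in the reductive elimination should turn (R) into (S). Site selectivity for acylation at C8a and not at C5 is secured by the bromine on C8a, chemoselectivity of nickel for C4–OMe over the aryl and acetal C–O bonds by the naphthalene ring on C4, and direct aryl–benzyl coupling is avoided because nickel is added only after all Grignard 15 has been converted into alkoxide 16.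

Step 8
Reactants: 17 (S)-4-[8-methoxy-4-(methoxymethoxy)naphthalen-1-yl]-7,8-bis(methoxymethoxy)-3,4-dihydronaphthalen-1(2H)-one
Product: 18 (S)-7,8-dihydroxy-4-(4-hydroxy-8-methoxynaphthalen-1-yl)-3,4-dihydronaphthalen-1(2H)-one
Conditions: conc. HCl (cat.), MeOH, 50 °C
Reagents that add atoms: none
Why: Acid-catalysed transacetalisation to methanol should cleave the three MOM acetals and leave the naphthyl methyl ether, the ketone and the (S) centre at C4 unchanged, since C4 has no enolisation or ionisation pathway under these conditions.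

**Compound list**
1 | 5-methoxynaphthalen-1-ol | COc1cccc2c(O)cccc12 | starting material
2 | 4-bromo-5-methoxynaphthalen-1-ol | COc1cccc2c(O)ccc(Br)c12 | intermediate
3 | 1-bromo-8-methoxy-4-(methoxymethoxy)naphthalene | COCOc1ccc(Br)c2c(OC)cccc12 | intermediate
4 | 2-bromo-3-hydroxy-4-methoxybenzaldehyde | COc1ccc(C=O)c(Br)c1O | starting material
5 | 2-bromo-3,4-dihydroxybenzaldehyde | O=Cc1ccc(O)c(O)c1Br | intermediate
6 | 2-bromo-3,4-bis(methoxymethoxy)benzaldehyde | COCOc1ccc(C=O)c(Br)c1OCOC | intermediate
7 | [8-methoxy-4-(methoxymethoxy)naphthalen-1-yl]lithium | [Li]c1ccc(OCOC)c2cccc(OC)c12 | intermediate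
8 | chloro[8-methoxy-4-(methoxymethoxy)naphthalen-1-yl]zinc | Cl[Zn]c1ccc(OCOC)c2cccc(OC)c12 | intermediate
9 | butyl[8-methoxy-4-(methoxymethoxy)naphthalen-1-yl]zinc | CCCC[Zn]c1ccc(OCOC)c2cccc(OC)c12 | intermediate
10 | (R)-[2-bromo-3,4-bis(methoxymethoxy)phenyl][8-methoxy-4-(methoxymethoxy)naphthalen-1-yl]methanol | O[C@@H](c1ccc(OCOC)c(OCOC)c1Br)c1ccc(OCOC)c2cccc(OC)c12 | intermediate
11 | 1-[(R)-[2-bromo-3,4-bis(methoxymethoxy)phenyl](methoxy)methyl]-8-methoxy-4-(methoxymethoxy)naphthalene | CO[C@@H](c1ccc(OCOC)c(OCOC)c1Br)c1ccc(OCOC)c2cccc(OC)c12 | intermediate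
12 | 1-ethoxycyclopropan-1-ol | CCOC1(O)CC1 | starting material
13 | bromomagnesium 1-ethoxycyclopropan-1-olate | CCOC1(O[Mg]Br)CC1 | intermediate
14 | cyclopropanone | O=C1CC1 | intermediate
15 | bromo{6-[(R)-methoxy[8-methoxy-4-(methoxymethoxy)naphthalen-1-yl]methyl]-2,3-bis(methoxymethoxy)phenyl}magnesium | CO[C@@H](c1ccc(OCOC)c(OCOC)c1[Mg]Br)c1ccc(OCOC)c2cccc(OC)c12 | intermediate
16 | bromomagnesium 1-{6-[(R)-methoxy[8-methoxy-4-(methoxymethoxy)naphthalen-1-yl]methyl]-2,3-bis(methoxymethoxy)phenyl}cyclopropan-1-olate | CO[C@@H](c1ccc(OCOC)c(OCOC)c1C1(O[Mg]Br)CC1)c1ccc(OCOC)c2cccc(OC)c12 | intermediate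
17 | (S)-4-[8-methoxy-4-(methoxymethoxy)naphthalen-1-yl]-7,8-bis(methoxymethoxy)-3,4-dihydronaphthalen-1(2H)-one | COc1cccc2c(OCOC)ccc([C@@H]3CCC(=O)c4c3ccc(OCOC)c4OCOC)c12 | intermediate
18 | (S)-7,8-dihydroxy-4-(4-hydroxy-8-methoxynaphthalen-1-yl)-3,4-dihydronaphthalen-1(2H)-one | COc1cccc2c(O)ccc([C@@H]3CCC(=O)c4c3ccc(O)c4O)c12 | target

Total step count: 8. Longest linear sequence: 6 steps (1, 2, 5, 6, 7, 8; the branch through steps 3 and 4 is equally long).

**Steps most likely to fail**

1. Step 7 (Proposed new method).
- What may go wrong: β-carbon elimination at the benzyl nickel alkoxide may be too slow. Then β-hydride elimination of the homoenolate, protonolysis of the opened chain, or ionisation of the benzylic nickel species with loss of configuration at C4 could take over.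
- Fallback (known chemistry, from aldehyde 6 with bromide 3, back to 17):
  - Wittig olefination of 6 with Ph3P=CHCO2Et (toluene, 80 °C) should give ethyl (E)-3-[2-bromo-3,4-bis(methoxymethoxy)phenyl]prop-2-enoate F1.
  - Bromide 3 is converted with n-BuLi and B(OMe)3, then aqueous work-up, into [8-methoxy-4-(methoxymethoxy)naphthalen-1-yl]boronic acid F2.
  - Hayashi–Miyaura 1,4-addition of F2 to F1 with Rh(acac)(C2H4)2 and the BINAP enantiomer that delivers the aryl group to the Re face of C3 (dioxane/H2O, 100 °C) should set the diarylmethine centre in ethyl (S)-3-[2-bromo-3,4-bis(methoxymethoxy)phenyl]-3-[8-methoxy-4-(methoxymethoxy)naphthalen-1-yl]propanoate F3.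
  - LiOH (THF/H2O) should give (S)-3-[2-bromo-3,4-bis(methoxymethoxy)phenyl]-3-[8-methoxy-4-(methoxymethoxy)naphthalen-1-yl]propanoic acid F4.
  - Arndt–Eistert homologation: the mixed anhydride (i-BuOCOCl, N-methylmorpholine) and TMSCHN2 should give (S)-4-[2-bromo-3,4-bis(methoxymethoxy)phenyl]-1-diazo-4-[8-methoxy-4-(methoxymethoxy)naphthalen-1-yl]butan-2-one F5. Wolff rearrangement (silver benzoate, AgO2CPh, dioxane/H2O) should then give (S)-4-[2-bromo-3,4-bis(methoxymethoxy)phenyl]-4-[8-methoxy-4-(methoxymethoxy)naphthalen-1-yl]butanoic acid F6.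
  - Parham cyclisation of F6 (n-BuLi, 2.2 equiv, THF, −100 °C), through the lithium carboxylate, should close C1–C8a at the brominated carbon and return to 17.

2. Step 5.
- What may go wrong: the peri-methoxy group may slow aryl transfer from zinc, so that the uncatalysed, unselective addition competes and enantiofacial control is poor.
- Fallback (from 3 and 6, back to 10):
  - Lithium reagent 7 is added directly to 6 (THF, −78 °C) to give racemic [2-bromo-3,4-bis(methoxymethoxy)phenyl][8-methoxy-4-(methoxymethoxy)naphthalen-1-yl]methanol F7.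
  - Esterification with (S)-2-methoxy-2-phenylacetic acid (DCC, DMAP, CH2Cl2) and chromatographic separation of the two diastereomers should give (R)-[2-bromo-3,4-bis(methoxymethoxy)phenyl][8-methoxy-4-(methoxymethoxy)naphthalen-1-yl]methyl (S)-2-methoxy-2-phenylacetate F8.
  - Saponification (LiOH, THF/MeOH/H2O) should release 10.

3. Step 1.
- What may go wrong: bromination ortho to the hydroxyl (C2) or in the methoxy-bearing ring (C8), or oxidation of the electron-rich naphthol towards the quinone.
- Fallback (from 1, back to 2):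
  - Silylation (TIPSCl, imidazole, DMF) should give triisopropyl[(5-methoxynaphthalen-1-yl)oxy]silane F9.
  - Methoxy-directed peri-lithiation at C4 (t-BuLi, cyclohexane, 25 °C) and quench with BrCF2CF2Br should give [(4-bromo-5-methoxynaphthalen-1-yl)oxy]triisopropylsilane F10.
  - Desilylation (TBAF, THF, 0 °C) should give 2.

**Further compounds**
F1 | step 7 | ethyl (E)-3-[2-bromo-3,4-bis(methoxymethoxy)phenyl]prop-2-enoate | CCOC(=O)/C=C/c1ccc(OCOC)c(OCOC)c1Br
F2 | step 7 | [8-methoxy-4-(methoxymethoxy)naphthalen-1-yl]boronic acid | OB(O)c1ccc(OCOC)c2cccc(OC)c12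
F3 | step 7 | ethyl (S)-3-[2-bromo-3,4-bis(methoxymethoxy)phenyl]-3-[8-methoxy-4-(methoxymethoxy)naphthalen-1-yl]propanoate | CCOC(=O)C[C@H](c1ccc(OCOC)c(OCOC)c1Br)c1ccc(OCOC)c2cccc(OC)c12
F4 | step 7 | (S)-3-[2-bromo-3,4-bis(methoxymethoxy)phenyl]-3-[8-methoxy-4-(methoxymethoxy)naphthalen-1-yl]propanoic acid | OC(=O)C[C@H](c1ccc(OCOC)c(OCOC)c1Br)c1ccc(OCOC)c2cccc(OC)c12
F5 | step 7 | (S)-4-[2-bromo-3,4-bis(methoxymethoxy)phenyl]-1-diazo-4-[8-methoxy-4-(methoxymethoxy)naphthalen-1-yl]butan-2-one | [N-]=[N+]=CC(=O)C[C@H](c1ccc(OCOC)c(OCOC)c1Br)c1ccc(OCOC)c2cccc(OC)c12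
F6 | step 7 | (S)-4-[2-bromo-3,4-bis(methoxymethoxy)phenyl]-4-[8-methoxy-4-(methoxymethoxy)naphthalen-1-yl]butanoic acid | OC(=O)CC[C@H](c1ccc(OCOC)c(OCOC)c1Br)c1ccc(OCOC)c2cccc(OC)c12
F7 | step 5 | racemic [2-bromo-3,4-bis(methoxymethoxy)phenyl][8-methoxy-4-(methoxymethoxy)naphthalen-1-yl]methanol | OC(c1ccc(OCOC)c(OCOC)c1Br)c1ccc(OCOC)c2cccc(OC)c12
F8 | step 5 | (R)-[2-bromo-3,4-bis(methoxymethoxy)phenyl][8-methoxy-4-(methoxymethoxy)naphthalen-1-yl]methyl (S)-2-methoxy-2-phenylacetate | CO[C@H](C(=O)O[C@@H](c1ccc(OCOC)c(OCOC)c1Br)c1ccc(OCOC)c2cccc(OC)c12)c1ccccc1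
F9 | step 1 | triisopropyl[(5-methoxynaphthalen-1-yl)oxy]silane | COc1cccc2c(O[Si](C(C)C)(C(C)C)C(C)C)cccc12
F10 | step 1 | [(4-bromo-5-methoxynaphthalen-1-yl)oxy]triisopropylsilane | COc1cccc2c(O[Si](C(C)C)(C(C)C)C(C)C)ccc(Br)c12
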